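The constants to be had before any new flask is run are a rate constant and an activation energy for the main step, in which starting material and coupling partner give target on the catalyst; the earlier runs below supply both, and the flasks asked about differ in temperature.

| setting | zeta | delta | east | north-west | south-east | west |
|---|---|---|---|---|---|---|
| starting material | 0.010 M | 0.010 M | 0.010 M | 0.010 M | 0.010 M | 0.010 M |
| coupling partner | 0.35 equiv | 1.4 equiv | 0.700 equiv | 0.700 equiv | 0.700 equiv | 0.700 equiv |
| second substrate | 1 equiv | 1 equiv | 1.00 equiv | 1.00 equiv | 1.00 equiv | 1.00 equiv |
| catalyst | 4.2 mol% | 4.2 mol% | 4.2 mol% | 4.2 mol% | 4.2 mol% | 4.2 mol% |
| temperature | −5 °C | 38 °C | 0 °C | 25 °C | 50 °C | 75 °C |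
| remark | run made earlier | run made earlier |  |  |  |  |
| time |  |  | 2.0 d | 2.0 d | 2.0 d | 2.0 d |

| run | time / h | target / % |
|---|---|---|
| zeta | 5.00 | 1.1 |
| zeta | 10.0 | 3.5 |
| zeta | 15.0 | 2.9 |
| zeta | 20.0 | 3.3 |
| zeta | 25.0 | 4.9 |
| zeta | 30.0 | 6.0 |
| delta | 0.833 | 10.0 |
| delta | 1.50 | 16.6 |
| delta | 2.50 | 20.3 |
| delta | 3.00 | 25.3 |
| delta | 4.00 | 24.4 |
| delta | 5.00 | 28.2 |

(each reading ± 1 percentage point)



* which flask leads in amount of target, in percent of the starting material charged ("all alike" within 1.5 percentage points) (east / north-west / south-east / west / all alike)
* how much target is there at the end, in percent of the starting material charged: east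
* how much target is there at the end, in percent of the starting material charged: north-west
* how much target is there at the end, in percent of the starting material charged: south-east
* how much target is there at the end, in percent of the starting material charged: west

Take the main step alone, first order in coupling partner and, with the partner held at its charge, pseudo-first-order in starting material. The zeta run makes target at 0.00200 h⁻¹ of the charge, read over its whole length, and the delta run at 0.120 h⁻¹, read at its first point. Dividing each by its partner equivalents gives an activation energy of 43.7 kJ mol⁻¹, a reading that carries the scatter. Carried to east, this gives starting material a lifetime of 175 h, so east counts 0.275 lifetimes in the asked time, and this lifetime count is what the flask is reckoned by. The count alone gives east 24.0% of target, and the hotter flasks count 1.38, 5.39 and 17.3, so the main step by itself favours west, with the largest count.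

The next process reverses this. After its third reading the delta run rises at 0.0316 h⁻¹, less than its opening rate, and that slowing is read here as target being lost while it is made. Treating the delta run as level at its last reading, so that making and loss balance there, and with 54.9% of the starting material counted as left, the loss constant over the making constant reads 1.95 in delta, an estimate that carries the scatter. If the loss ignores the partner and shares the main step's temperature dependence, it becomes 3.89 at this charge, a selectivity factor. Target is then the difference of the exponentials of minus the count and minus the factor times the count, divided by the factor less one: 14.4% in east, 8.54% in north-west and 0.157% in south-east, with west lower again.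

The rest is the coupling partner, the limiting reagent by charge, of which east's counted conversion takes about a third. Both earlier runs carried 1 equiv of second substrate, so they do not vary that charge, and it enters this reckoning with no number. This reckoning therefore commits to east leading.

The forecast named north-west as leader, with 23%, 32%, 10% and 3% from east to west, and of the levelling in delta it said “I read it as catalyst death”.

East leads with 18.2% of target, against 5.38% in north-west, 0.00529% in south-east and 0% in west.

    second substrate + coupling partner + catalyst → catalyst + second product (k = 18000 M⁻² h⁻¹, Ea = 53.0 kJ mol⁻¹)
    catalyst + target → catalyst + over-reaction product (k = 1100 M⁻¹ h⁻¹, Ea = 57.0 kJ mol⁻¹)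
    starting material + coupling partner + catalyst → catalyst + target (k = 49000 M⁻² h⁻¹, Ea = 44.0 kJ mol⁻¹)
    (constants at 50 °C)

At the asked time east holds 76.6% of its starting material, and its lifetime count of 0.275 gives 76.0%. The neighbour flask, east with 2.80 equiv of coupling partner and all else held, counts 1.10 lifetimes, which leaves 33.3%, and that flask holds 32.6% of starting material beside 51.1% of target.

The data were generated by integration from invented constants, noise included.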